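Find the feed.

| flask | solid substrate | remark | time |
|---|---|---|---|
| south | 22 mM | run made earlier |  |
| cedar | 40 mM |  | 100 h |
| maple | 20 mM |  | 30 h |

- south (time / h: ring / %, solid substrate / %): 1.33: 0, 98; 4.00: 3, 93; 6.00: 7, 86; 10.0: 15, 78

(standard deviation of a reading: 1.5 percentage points)

- a species is counted by the solid substrate in it: one open dimer or side product counts as two
- given per volume of solution although it is solid: solid substrate
- reactions considered so far: starting material -> ring; solid substrate <-> starting material; starting material -> decomposition product; 2 starting material <-> open dimer; starting material + ring -> side product
- at the start none of the solid substrate is in solution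
- what has only dissolved of solid substrate counts as not reacted

- which one finishes higher in amount of ring, in percent of the solid substrate charged ("neither" within 2 percentage points) (cedar / maple / neither)
- amount of ring at the end, in percent of the solid substrate charged, cedar
- amount of ring at the end, in percent of the solid substrate charged, maple

Take dissolved starting material as the concentration that sets the order of the rate. Assume that while solid stands, the solution stays near a level that does not follow the amount of solid, which makes the loss of solid pseudo-zero-order. Call the feed F, the mM of solid substrate leaving the solid each hour. The south run's readings show a loss of 22.0% of its 22 mM in 10.0 h, so F reads as 0.484 mM h⁻¹, with the scatter of those readings, and the estimate for how long a charge lasts is its concentration divided by F.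

Now build the flask up. Start with the main step, starting material to ring, and nothing else. Maple then holds 72.6% ring at 30 h, while cedar's charge lasts 82.6 h, shorter than its 100 h, so cedar reaches 100 percent. Next add the stock held in solution. At 10.0 h the south run showed 15% ring, a gap of 1.54 mM behind the solid lost, and holding that back brings maple down to 64.9%. Cedar has 17.4 h left for its stock to drain, so leave it unchanged. Finally add the side product, which consumes ring and starting material together. The south run's readings give it no size, so treat both figures as estimated ceilings, and with cedar's the higher by 35 percentage points, commit to cedar above maple without a firmer number.

The forecast gives cedar as higher, with 65% for cedar and 43% for maple, holding that “The higher concentration favours dimer and side product”.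

The flasks give cedar as higher, with 55.0% in cedar and 46.5% in maple.

    starting material → ring (k = 1.13 × 10⁻⁴ s⁻¹)
    solid substrate ⇌ starting material, rate k2*(cs2 - [starting material]) while solid is left; crystals form when [starting material] > cs2 (solubility = 6.70 mM, k = 2.05 × 10⁻⁵ s⁻¹)
    starting material → decomposition product (k = 1.02 × 10⁻⁷ s⁻¹)
    2 starting material ⇌ open dimer (K = 237 M⁻¹, k = 0.00898 M⁻¹ s⁻¹)
    starting material + ring → side product (k = 0.00265 M⁻¹ s⁻¹)

Maple lost 64.7% of its solid substrate by 30.0 h, a feed of 0.431 mM h⁻¹. Cedar, with twice the charge, fed 0.432 mM h⁻¹ up to 50.0 h, about the same as maple. By 100 h, later than the 82.6 h that F gave its charge, cedar's solid substrate stands at 0%, with 44.6% side product beside its ring. Charge the neighbour of maple with 5.0 mM instead: F gives it 10.3 h, shorter than its 30 h. At 30.0 h that neighbour's solid substrate stands at 0%, its side product at 10.0% and its ring at 89.1%.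

All runs stem from a simulated flask from invented constants; noise was put on by code.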